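**Plan**
- Retrosynthesis: cut the senecioate C–O bond first, then ring B (the pyran-2-one) at C3=C4 and O1–C2, then ring A at C8–C8a, C6–C7 and C4a–C8a, and last the bond between C1′ and the alkyne carbon.
- Enabling feature: ring A is a 1,2,3,4-tetrasubstituted benzene in which C8 (side chain) lies between the oxygen-bearing carbons C7 (OMe) and C8a (O1). This is a 2-alkyl-3-methoxyphenol, the pattern a vinylketene/methoxyalkyne benzannulation delivers.
- Forward order: the five-carbon side chain is joined to methoxyacetylide, ring A is built around it from cyclobutenone, ring B follows by ortho-formylation and intramolecular Wittig lactonization, and the ketone and ester are set last.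
- Stereochemistry: the only stereocenter, C1′ (R), comes from Felkin–Anh addition of lithium methoxyacetylide to the (S)-α-silyloxy aldehyde made from (S)-2-hydroxy-3-methylbutanoic acid. The controlling C2′ carbinol is later oxidized to the ketone.

Key step: step 8

Remark on numbering: coumarin numbering (O1, C2 to C8a) is used for the core; C1′ and C2′ are the carbinol and carbonyl carbons of the C8 side chain.
Assumption: the C3 epimers of the propargylic alcohol from step 4 are separable by chromatography on base-washed silica.

**Route**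

Step 1
Reactants: 1 (S)-2-hydroxy-3-methylbutanoic acid
Product: 2 methyl (S)-2-hydroxy-3-methylbutanoate
Conditions: MeOH, H2SO4 (cat.), reflux
Reagents that add atoms: methanol, CO
Why: Fischer esterification in excess methanol is routine for α-hydroxy acids and leaves the carbinol stereocenter untouched.

Step 2
Reactants: 2 methyl (S)-2-hydroxy-3-methylbutanoate
Product: 3 methyl (S)-3-methyl-2-(triethylsilyloxy)butanoate
Conditions: Et3SiCl, imidazole, CH2Cl2, 0 °C to rt
Reagents that add atoms: chlorotriethylsilane, CC[Si](Cl)(CC)CC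
Why: Imidazole-promoted O-silylation installs a non-chelating group that supports Felkin–Anh control in step 4 and can later be removed ahead of a tert-butyldimethylsilyl ether.

Step 3
Reactants: 3 methyl (S)-3-methyl-2-(triethylsilyloxy)butanoate
Product: 4 (S)-3-methyl-2-(triethylsilyloxy)butanal
Conditions: i-Bu2AlH (1.1 equiv), CH2Cl2, −78 °C; MeOH, then aq. KNaC4H4O6
Reagents that add atoms: none
Why: Partial ester reduction with i-Bu2AlH at low temperature stops at the aldehyde for α-silyloxy esters because the tetrahedral aluminium hemiacetal persists until work-up; the aldehyde would be used crude to avoid α-epimerization.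

Step 4
Reactants: 4 (S)-3-methyl-2-(triethylsilyloxy)butanal; 5 chloroacetaldehyde dimethyl acetal (2-chloro-1,1-dimethoxyethane)
Product: 7 (3R,4S)-1-methoxy-5-methyl-4-(triethylsilyloxy)hex-1-yn-3-ol, via lithium methoxyacetylide 6 (not isolated)
Conditions: 5, LiNEt2 (3 equiv per 5), THF, 0 °C; then 4, −78 °C; pH 7 phosphate buffer at −78 °C; chromatography on Et3N-treated silica
Reagents that add atoms: none
Why: Twofold elimination (MeOH, then HCl) and deprotonation of 5 by the amide base gives acetylide 6, whose 1,2-addition to the aldehyde under non-chelating conditions should follow the polar Felkin–Anh model (C–OSi bond anti to the incoming nucleophile, attack past H), giving the 3R carbinol anti to the 4S silyloxy group; the minor 3S epimer is removed by chromatography.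

Step 5
Reactants: 7 (3R,4S)-1-methoxy-5-methyl-4-(triethylsilyloxy)hex-1-yn-3-ol
Product: 8 (3R,4S)-3-(tert-butyldimethylsilyloxy)-1-methoxy-5-methyl-4-(triethylsilyloxy)hex-1-yne
Conditions: t-BuMe2SiCl, imidazole, DMAP (cat.), DMF, rt
Reagents that add atoms: tert-butyl(chloro)dimethylsilane, CC(C)(C)[Si](C)(C)Cl
Why: Base-buffered silylation caps the acid-sensitive alkoxyalkynyl carbinol before it can undergo Meyer–Schuster rearrangement, and gives a benzylic-position ether robust enough for the steps up to 13.

Step 6
Reactants: 9 3-oxocyclobutane-1-carboxylic acid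
Product: 10 3-bromocyclobutan-1-one
Conditions: HgO, Br2, MgSO4, CH2Cl2, reflux
Reagents that add atoms: bromine, BrBr
Why: The Cristol–Firth variant of the Hunsdiecker bromodecarboxylation converts the acid, through its acyl hypobromite and a cyclobutyl radical, into the bromide.

Step 7
Reactants: 10 3-bromocyclobutan-1-one
Product: 11 cyclobut-2-en-1-one
Conditions: n-Bu3N, neat, rt, reduced pressure, distillate trapped at −78 °C
Reagents that add atoms: none
Why: E1cB dehydrobromination of the β-bromo ketone by a non-nucleophilic tertiary amine gives the enone, which is distilled out as it forms and kept as a cold solution to limit polymerization.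

Step 8
Reactants: 8 (3R,4S)-3-(tert-butyldimethylsilyloxy)-1-methoxy-5-methyl-4-(triethylsilyloxy)hex-1-yne; 11 cyclobut-2-en-1-one
Product: 16 2-[(1R,2S)-1-(tert-butyldimethylsilyloxy)-3-methyl-2-(triethylsilyloxy)butyl]-3-methoxyphenol, via vinylketene 12 (not isolated), via vinylcyclobutenone 13 (not isolated), via dienylketene 14 (not isolated), via cyclohexadienone 15 (not isolated)
Conditions: 11 (3 equiv, in portions), toluene, sealed tube, 80 °C then 110 °C; crude stirred with K2CO3, MeOH, rt (returns any O-acylated phenol)
Reagents that add atoms: none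
Why: Heating opens 11 by conrotatory 4π electrocyclic cleavage to vinylketene 12, whose carbonyl carbon is attacked by the alkyne carbon remote from methoxy in a regiospecific (2+2) cycloaddition that forms C8–C8a and C6–C7 and gives 4-vinylcyclobutenone 13. A second, reversible 4π opening gives dienylketene 14, and the isomer with the vinyl group cis to the ketene closes ring A by thermal disrotatory 6π electrocyclization (C4a–C8a bond) to cyclohexadienone 15, which tautomerizes irreversibly to phenol 16. The closest known reaction type is the Danheiser benzannulation of cyclobutenones with alkoxyalkynes, which gives 2-substituted 3-alkoxyphenols. No lasting stereocenter is formed (the sp3 carbons of 13 and 15 disappear on ring opening and aromatization), and the two silyloxy carbinol centers are not touched under neutral thermal conditions. The step needs regioselectivity only, and the polarization of the O-methyl ynol ether secures it by placing the side chain ortho and the methoxy group meta to the new hydroxyl; a methyl ynol ether also cannot fragment by retro-ene loss of an alkene.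

Step 9
Reactants: 16 2-[(1R,2S)-1-(tert-butyldimethylsilyloxy)-3-methyl-2-(triethylsilyloxy)butyl]-3-methoxyphenol
Product: 18 3-[(1R,2S)-1-(tert-butyldimethylsilyloxy)-3-methyl-2-(triethylsilyloxy)butyl]-2-hydroxy-4-methoxybenzaldehyde, via hydroxymethylphenol 17 (not isolated)
Conditions: MgCl2, Et3N, (CH2O)n, THF, reflux; cold aq. citric acid work-up
Reagents that add atoms: paraformaldehyde (formaldehyde), C=O
Why: In the magnesium-mediated ortho-formylation (Casnati–Skattebøl) the magnesium phenoxide delivers formaldehyde to the only free ortho position, which is also para to methoxy, and the benzylic alkoxide 17 is oxidized by a second formaldehyde through hydride transfer.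

Step 10
Reactants: 18 3-[(1R,2S)-1-(tert-butyldimethylsilyloxy)-3-methyl-2-(triethylsilyloxy)butyl]-2-hydroxy-4-methoxybenzaldehyde
Product: 20 8-[(1R,2S)-1-(tert-butyldimethylsilyloxy)-3-methyl-2-(triethylsilyloxy)butyl]-7-methoxy-2H-chromen-2-one, via phosphoranylidene ester 19 (not isolated)
Conditions: Ph3P=C=C=O (1.2 equiv), toluene, 100 °C
Reagents that add atoms: ketenylidenetriphenylphosphorane, O=C=C=P(c1ccccc1)(c1ccccc1)c1ccccc1
Why: The Bestmann cumulated ylide adds the phenol O–H to give ester-stabilized ylide 19, which closes ring B by intramolecular Wittig olefination of the ortho formyl group (domino addition–Wittig route to coumarins), necessarily giving the cis olefin without the high temperatures of the intermolecular variant.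

Step 11
Reactants: 20 8-[(1R,2S)-1-(tert-butyldimethylsilyloxy)-3-methyl-2-(triethylsilyloxy)butyl]-7-methoxy-2H-chromen-2-one
Product: 21 8-[(1R,2S)-1-(tert-butyldimethylsilyloxy)-2-hydroxy-3-methylbutyl]-7-methoxy-2H-chromen-2-one
Conditions: PPTS (cat.), MeOH/CH2Cl2, 0 °C to rt
Reagents that add atoms: none
Why: Mild acid-catalysed methanolysis cleaves a secondary triethylsilyl ether much faster than the bulkier secondary tert-butyldimethylsilyl ether (selective silyl ether cleavage), and the lactone is inert to these conditions.

Step 12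
Reactants: 21 8-[(1R,2S)-1-(tert-butyldimethylsilyloxy)-2-hydroxy-3-methylbutyl]-7-methoxy-2H-chromen-2-one
Product: 22 8-[(1R)-1-(tert-butyldimethylsilyloxy)-3-methyl-2-oxobutyl]-7-methoxy-2H-chromen-2-one
Conditions: Dess–Martin periodinane, NaHCO3, CH2Cl2, 0 °C to rt
Reagents that add atoms: none
Why: Buffered Dess–Martin oxidation converts the hindered secondary alcohol into the ketone under neutral conditions that should not enolize the adjacent benzylic silyloxy stereocenter.

Step 13
Reactants: 22 8-[(1R)-1-(tert-butyldimethylsilyloxy)-3-methyl-2-oxobutyl]-7-methoxy-2H-chromen-2-one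
Product: 23 8-[(1R)-1-hydroxy-3-methyl-2-oxobutyl]-7-methoxy-2H-chromen-2-one
Conditions: HF·pyridine, pyridine, THF, 0 °C to rt
Reagents that add atoms: none
Why: Fluoride-mediated desilylation with buffered HF·pyridine attacks silicon only and avoids basic fluoride sources, so the C1′–O bond and the configuration of the enolizable α-ketol carbon should be retained.

Step 14
Reactants: 23 8-[(1R)-1-hydroxy-3-methyl-2-oxobutyl]-7-methoxy-2H-chromen-2-one; 24 3-methylbut-2-enoyl chloride
Product: 25 (1R)-1-(7-methoxy-2-oxo-2H-chromen-8-yl)-3-methyl-2-oxobutyl 3-methylbut-2-enoate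
Conditions: 24 (1.5 equiv), pyridine, DMAP (cat.), CH2Cl2, 0 °C
Reagents that add atoms: none
Why: Nucleophile-catalysed acylation with a weak base (pyridine/DMAP esterification) is expected to avoid both dehydrochlorination of the acid chloride to a vinylketene, which would deconjugate the ester, and enolization of the α-acyloxy ketone.

**Compound list**

1 | (S)-2-hydroxy-3-methylbutanoic acid | CC(C)[C@H](O)C(=O)O | starting material
2 | methyl (S)-2-hydroxy-3-methylbutanoate | CC(C)[C@H](O)C(=O)OC | intermediate
3 | methyl (S)-3-methyl-2-(triethylsilyloxy)butanoate | CC(C)[C@H](O[Si](CC)(CC)CC)C(=O)OC | intermediate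
4 | (S)-3-methyl-2-(triethylsilyloxy)butanal | CC(C)[C@H](O[Si](CC)(CC)CC)C=O | intermediate
5 | chloroacetaldehyde dimethyl acetal (2-chloro-1,1-dimethoxyethane) | COC(CCl)OC | starting material
6 | lithium methoxyacetylide | [Li]C#COC | intermediate
7 | (3R,4S)-1-methoxy-5-methyl-4-(triethylsilyloxy)hex-1-yn-3-ol | COC#C[C@@H](O)[C@@H](O[Si](CC)(CC)CC)C(C)C | intermediate
8 | (3R,4S)-3-(tert-butyldimethylsilyloxy)-1-methoxy-5-methyl-4-(triethylsilyloxy)hex-1-yne | COC#C[C@@H](O[Si](C)(C)C(C)(C)C)[C@@H](O[Si](CC)(CC)CC)C(C)C | intermediate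
9 | 3-oxocyclobutane-1-carboxylic acid | O=C1CC(C1)C(=O)O | starting material
10 | 3-bromocyclobutan-1-one | O=C1CC(Br)C1 | intermediate
11 | cyclobut-2-en-1-one | O=C1C=CC1 | intermediate
12 | vinylketene (buta-1,3-dien-1-one) | C=CC=C=O | intermediate
13 | 2-[(1R,2S)-1-(tert-butyldimethylsilyloxy)-3-methyl-2-(triethylsilyloxy)butyl]-4-ethenyl-3-methoxycyclobut-2-en-1-one (C4 unassigned) | O=C1C([C@@H](O[Si](C)(C)C(C)(C)C)[C@@H](O[Si](CC)(CC)CC)C(C)C)=C(OC)C1C=C | intermediate
14 | (3E)-2-[(1R,2S)-1-(tert-butyldimethylsilyloxy)-3-methyl-2-(triethylsilyloxy)butyl]-3-methoxyhexa-1,3,5-trien-1-one | O=C=C([C@@H](O[Si](C)(C)C(C)(C)C)[C@@H](O[Si](CC)(CC)CC)C(C)C)/C(OC)=C\C=C | intermediate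
15 | 2-[(1R,2S)-1-(tert-butyldimethylsilyloxy)-3-methyl-2-(triethylsilyloxy)butyl]-3-methoxycyclohexa-2,4-dien-1-one | O=C1CC=CC(OC)=C1[C@@H](O[Si](C)(C)C(C)(C)C)[C@@H](O[Si](CC)(CC)CC)C(C)C | intermediate
16 | 2-[(1R,2S)-1-(tert-butyldimethylsilyloxy)-3-methyl-2-(triethylsilyloxy)butyl]-3-methoxyphenol | COc1cccc(O)c1[C@@H](O[Si](C)(C)C(C)(C)C)[C@@H](O[Si](CC)(CC)CC)C(C)C | intermediate
17 | 2-[(1R,2S)-1-(tert-butyldimethylsilyloxy)-3-methyl-2-(triethylsilyloxy)butyl]-6-(hydroxymethyl)-3-methoxyphenol (present as its magnesium salt) | COc1ccc(CO)c(O)c1[C@@H](O[Si](C)(C)C(C)(C)C)[C@@H](O[Si](CC)(CC)CC)C(C)C | intermediate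
18 | 3-[(1R,2S)-1-(tert-butyldimethylsilyloxy)-3-methyl-2-(triethylsilyloxy)butyl]-2-hydroxy-4-methoxybenzaldehyde | COc1ccc(C=O)c(O)c1[C@@H](O[Si](C)(C)C(C)(C)C)[C@@H](O[Si](CC)(CC)CC)C(C)C | intermediate
19 | 2-[(1R,2S)-1-(tert-butyldimethylsilyloxy)-3-methyl-2-(triethylsilyloxy)butyl]-6-formyl-3-methoxyphenyl (triphenylphosphoranylidene)acetate | COc1ccc(C=O)c(OC(=O)C=P(c2ccccc2)(c2ccccc2)c2ccccc2)c1[C@@H](O[Si](C)(C)C(C)(C)C)[C@@H](O[Si](CC)(CC)CC)C(C)C | intermediate
20 | 8-[(1R,2S)-1-(tert-butyldimethylsilyloxy)-3-methyl-2-(triethylsilyloxy)butyl]-7-methoxy-2H-chromen-2-one | COc1ccc2ccc(=O)oc2c1[C@@H](O[Si](C)(C)C(C)(C)C)[C@@H](O[Si](CC)(CC)CC)C(C)C | intermediate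
21 | 8-[(1R,2S)-1-(tert-butyldimethylsilyloxy)-2-hydroxy-3-methylbutyl]-7-methoxy-2H-chromen-2-one | COc1ccc2ccc(=O)oc2c1[C@@H](O[Si](C)(C)C(C)(C)C)[C@@H](O)C(C)C | intermediate
22 | 8-[(1R)-1-(tert-butyldimethylsilyloxy)-3-methyl-2-oxobutyl]-7-methoxy-2H-chromen-2-one | COc1ccc2ccc(=O)oc2c1[C@@H](O[Si](C)(C)C(C)(C)C)C(=O)C(C)C | intermediate
23 | 8-[(1R)-1-hydroxy-3-methyl-2-oxobutyl]-7-methoxy-2H-chromen-2-one | COc1ccc2ccc(=O)oc2c1[C@@H](O)C(=O)C(C)C | intermediate
24 | 3-methylbut-2-enoyl chloride | CC(C)=CC(Cl)=O | starting material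
25 | (1R)-1-(7-methoxy-2-oxo-2H-chromen-8-yl)-3-methyl-2-oxobutyl 3-methylbut-2-enoate | COc1ccc2ccc(=O)oc2c1[C@@H](OC(=O)C=C(C)C)C(=O)C(C)C | target

**Step count**

Total steps: 14. Longest linear sequence: 12 steps (steps 1 to 5, then 8 to 14); steps 6 and 7 form the two-step branch to cyclobutenone.

**Steps most likely to fail**

Step 8. Oligomerization of cyclobutenone and of vinylketene 12 may outrun capture by the sterically shielded alkyne at the temperature needed for ring opening, and surplus ketene may acylate the product phenol. The fallback sets out from alkyne 8 and generates the same vinylketene at room temperature by a photochemical Wolff rearrangement, so the same three bonds still form. 3-Chloropropanoyl chloride and diazomethane would give 4-chloro-1-diazobutan-2-one F1, and dehydrochlorination with Et3N would give 1-diazobut-3-en-2-one F2. Irradiation of F2 (Pyrex-filtered mercury lamp, ClCH2CH2Cl, rt) in the presence of 8 should give 12 and then vinylcyclobutenone 13; brief warming to 80 °C carries 13 through 14 and 15 to phenol 16, where the route resumes.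

Step 4. Facial selectivity in the acetylide addition may be poor, because the Felkin–Anh bias of an α-silyloxy aldehyde toward a small lithium acetylide is only moderate, and the aldehyde may epimerize or the triethylsilyl group may migrate in the lithium alkoxide. The fallback sets out from the C3-epimeric mixture of alcohol 7 and replaces substrate control by reagent control. Oxidation with MnO2 in CH2Cl2 would give the ynone (4S)-1-methoxy-5-methyl-4-(triethylsilyloxy)hex-1-yn-3-one F3. Oxazaborolidine-catalysed (Corey–Bakshi–Shibata) reduction with catecholborane in toluene at −78 °C, using the catalyst enantiomer that overrides the syn-directing Felkin preference of the ketone and delivers the 3R carbinol, returns to 7 as a single epimer.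

Step 10. Addition of the hindered, hydrogen-bonded phenol to the cumulated ylide may be slow, leaving the ylide to decompose before the intramolecular Wittig closure. The fallback sets out from aldehyde 18 and closes ring B by olefin metathesis. Methylenation with Ph3PCH3Br and KOt-Bu (2.2 equiv) in THF would give 2-[(1R,2S)-1-(tert-butyldimethylsilyloxy)-3-methyl-2-(triethylsilyloxy)butyl]-6-ethenyl-3-methoxyphenol F4. Acylation with acryloyl chloride and Et3N in CH2Cl2 at 0 °C would give the corresponding aryl prop-2-enoate F5. Ring-closing metathesis with the second-generation Grubbs catalyst, RuCl2(=CHPh)(PCy3)(H2IMes), in toluene at 80 °C would then deliver coumarin 20.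

**Further compounds**

F1 | step 8 | 4-chloro-1-diazobutan-2-one | ClCCC(=O)C=[N+]=[N-]
F2 | step 8 | 1-diazobut-3-en-2-one | C=CC(=O)C=[N+]=[N-]
F3 | step 4 | (4S)-1-methoxy-5-methyl-4-(triethylsilyloxy)hex-1-yn-3-one | COC#CC(=O)[C@@H](O[Si](CC)(CC)CC)C(C)C
F4 | step 10 | 2-[(1R,2S)-1-(tert-butyldimethylsilyloxy)-3-methyl-2-(triethylsilyloxy)butyl]-6-ethenyl-3-methoxyphenol | COc1ccc(C=C)c(O)c1[C@@H](O[Si](C)(C)C(C)(C)C)[C@@H](O[Si](CC)(CC)CC)C(C)C
F5 | step 10 | 2-[(1R,2S)-1-(tert-butyldimethylsilyloxy)-3-methyl-2-(triethylsilyloxy)butyl]-6-ethenyl-3-methoxyphenyl prop-2-enoate | COc1ccc(C=C)c(OC(=O)C=C)c1[C@@H](O[Si](C)(C)C(C)(C)C)[C@@H](O[Si](CC)(CC)CC)C(C)C
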